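## Retrosynthetic overview

1. The target is traced back to its isopropenyl analogue (allylic oxidation of the side-chain methyl), and the lactone carbonyl is carried as the ring O–CH2 group of a cis-fused 3-methylidene-tetrahydrofuran with a free hydroxyl where the acetate will sit.
2. That tetrahydrofuran (second and last ring formed) comes from a 1,6-enyne, the prop-2-ynyl ether of a ring allylic alcohol. A gold-catalysed 5-exo-dig hydroxycyclization joins the inner alkyne carbon (the future lactone α-carbon) to ring carbon C4 and adds water to C5.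
3. Enabling feature: in the lactone ring the oxygen on C3 and the α-carbon on C4 are cis on the cyclohexane, the neighbouring C5–O bond is trans to that C4–C bond, and the α-carbon carries an exocyclic CH2. This is exactly the pattern written by anti carbo-oxygenation of a C4=C5 ring alkene with an alkyne tethered through the C3 oxygen.
4. The enyne comes from a cis-2,3-diol with a C4=C5 alkene, made from a cyclohex-3-en-2-ol by hydroxyl-directed epoxidation and epoxide-to-allylic-alcohol isomerization, then O-propargylation and O-angeloylation.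
5. The cyclohexene ring (first ring formed) comes from a catalytic enantioselective Diels–Alder reaction of ethyl (E)-3-methyl-4-oxobut-2-enoate with (E)-1-acetoxybutadiene, which sets C1, C2 and C6.

Key step: step 9

Core locants used in the names: C1 is the quaternary ring carbon, C2 the angelate carbinol, C3 the lactone carbinol, C4 the ring carbon bonded to the lactone α-carbon, C5 the acetate carbinol, C6 the carbon bearing the three-carbon side chain. α is the ring face of the C1 vinyl (earlier formyl) group, β the face of the C1 methyl group. Absolute configurations are those of the SMILES.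

Assumption: the facial sense of the oxazaborolidinium catalyst in step 1 is taken from its behaviour with 2-methyl-substituted enals; should it prove opposite for this dienophile, the (R)-catalyst would be used with no other change. The diene is used as the commercial E/Z mixture, of which only the E isomer reacts.

## Route

Step 1
Reactants: 1 ethyl (2E)-3-methyl-4-oxobut-2-enoate; 2 (1E)-buta-1,3-dien-1-yl acetate
Product: 3 ethyl 2α-acetoxy-1α-formyl-1β-methylcyclohex-3-ene-6β-carboxylate
Conditions: (S)-1-(2-methylphenyl)-3,3-diphenyltetrahydro-1H,3H-pyrrolo[1,2-c][1,3,2]oxazaborole (10 mol %), HN(SO2CF3)2 (10 mol %), 2 (3 equiv), CH2Cl2, −78 → −40 °C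
Reagents that add atoms: none
Why: In this Lewis-acid-catalysed Diels–Alder reaction the boron-bound formyl group dominates the dienophile LUMO, so the acetoxy-bearing diene terminus bonds to the formyl-bearing carbon (ortho rule, creating C1 and C2), endo orientation of that formyl group places it cis to the acetoxy group, the E geometry of 1 is transferred as the trans relation of formyl and ester (C6), and the chiral oxazaborolidinium cation shields one face of the s-trans enal to fix the absolute configuration.

Step 2
Reactants: 3 ethyl 2α-acetoxy-1α-formyl-1β-methylcyclohex-3-ene-6β-carboxylate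
Product: 4 ethyl 2α-acetoxy-1β-methyl-1α-vinylcyclohex-3-ene-6β-carboxylate
Conditions: Ph3PCH3Br (1.3 equiv), n-BuLi (1.25 equiv), THF, −78 → 0 °C
Reagents that add atoms: methyltriphenylphosphonium bromide, C[P+](c1ccccc1)(c1ccccc1)c1ccccc1.[Br-]
Why: Wittig methylenation of the non-enolizable α-quaternary aldehyde is fast at low temperature, so the acetate and the ethyl ester should be left untouched and no stereocenter is affected.

Step 3
Reactants: 4 ethyl 2α-acetoxy-1β-methyl-1α-vinylcyclohex-3-ene-6β-carboxylate
Product: 6 6β-acetyl-1β-methyl-1α-vinylcyclohex-3-en-2α-ol, via silyl ketone 5 (not isolated)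
Conditions: Me3SiCH2Li (6 equiv), THF–pentane, −78 → 0 °C; then MeOH, 23 °C
Reagents that add atoms: (trimethylsilyl)methyllithium, [Li]C[Si](C)(C)C
Why: Acyl substitution of the ester by the organolithium should stop at the ketone stage because the α-silyl ketone 5 is at once deprotonated on its silicon-bearing carbon (so C6 is not epimerized), methanol then cleaves the C–Si bond (protodesilylation) to leave the methyl ketone, and the same reagent cleaves the acetate to free the C2 hydroxyl.

Step 4
Reactants: 6 6β-acetyl-1β-methyl-1α-vinylcyclohex-3-en-2α-ol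
Product: 7 6β-isopropenyl-1β-methyl-1α-vinylcyclohex-3-en-2α-ol
Conditions: Ph3PCH3Br (3 equiv), n-BuLi (3 equiv), THF, 0 → 23 °C
Reagents that add atoms: methyltriphenylphosphonium bromide, C[P+](c1ccccc1)(c1ccccc1)c1ccccc1.[Br-]
Why: Wittig methylenation of the methyl ketone, with the alcohol carried as its lithium alkoxide, which at this temperature should not enter the anionic oxy-Cope rearrangement open to a 3-oxido-1,5-diene; no new stereocenter is formed.

Step 5
Reactants: 7 6β-isopropenyl-1β-methyl-1α-vinylcyclohex-3-en-2α-ol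
Product: 8 3α,4α-epoxy-6β-isopropenyl-1β-methyl-1α-vinylcyclohexan-2α-ol
Conditions: VO(acac)2 (5 mol %), t-BuOOH (1.5 equiv), CH2Cl2, 0 → 23 °C
Reagents that add atoms: tert-butyl hydroperoxide, CC(C)(C)OO
Why: In this hydroxyl-directed epoxidation the vanadium alkoxide of the C2 hydroxyl delivers the peroxide oxygen only to the α face of the adjacent C3=C4 alkene, so the epoxide should form cis to the hydroxyl (setting C3) while the vinyl and isopropenyl groups are left alone.

Step 6
Reactants: 8 3α,4α-epoxy-6β-isopropenyl-1β-methyl-1α-vinylcyclohexan-2α-ol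
Product: 9 6β-isopropenyl-1β-methyl-1α-vinylcyclohex-4-ene-2α,3α-diol
Conditions: Et2NH, n-BuLi (gives LiNEt2, 4 equiv), Et2O–THF, 0 → 35 °C; aqueous work-up
Reagents that add atoms: none
Why: In this base-promoted isomerization of an epoxide to an allylic alcohol by syn β-elimination only C5 carries a hydrogen syn to the epoxide oxygen (the C2 hydrogen is anti), so the C4–O bond should break, the alkene should form at C4=C5 and the C3–O bond keeps its α configuration.

Step 7
Reactants: 9 6β-isopropenyl-1β-methyl-1α-vinylcyclohex-4-ene-2α,3α-diol; 10 3-bromoprop-1-yne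
Product: 11 6β-isopropenyl-1β-methyl-3α-(prop-2-ynyloxy)-1α-vinylcyclohex-4-en-2α-ol
Conditions: NaH (1.05 equiv), THF–DMF, −20 °C; 10 (1.1 equiv), Bu4NI (catalytic), −20 → 0 °C
Reagents that add atoms: none
Why: In this Williamson ether synthesis with one equivalent of base the allylic, pseudo-equatorial C3 hydroxyl should be alkylated, whereas the axial C2 hydroxyl next to the quaternary carbon is too hindered to react at this temperature; no stereocenter is touched.

Step 8
Reactants: 11 6β-isopropenyl-1β-methyl-3α-(prop-2-ynyloxy)-1α-vinylcyclohex-4-en-2α-ol; 12 (2Z)-2-methylbut-2-enoic anhydride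
Product: 13 6β-isopropenyl-1β-methyl-3α-(prop-2-ynyloxy)-1α-vinylcyclohex-4-en-2α-yl (2Z)-2-methylbut-2-enoate
Conditions: LiN(SiMe3)2 (1.1 equiv), THF, −78 °C; 12 (1.5 equiv), −78 → 0 °C; aqueous NH4Cl
Reagents that add atoms: none
Why: O-Acylation of the hindered C2 lithium alkoxide by the symmetrical anhydride is fast at low temperature and avoids the nucleophilic catalysts that isomerize Z-2-methylbut-2-enoates to the E isomers, so the angelate geometry should be kept.

Step 9
Reactants: 13 6β-isopropenyl-1β-methyl-3α-(prop-2-ynyloxy)-1α-vinylcyclohex-4-en-2α-yl (2Z)-2-methylbut-2-enoate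
Product: 14 (3aR,4S,5S,6S,7S,7aR)-6-ethenyl-4-hydroxy-6-methyl-3-methylidene-5-(prop-1-en-2-yl)octahydro-1-benzofuran-7-yl (2Z)-2-methylbut-2-enoate
Conditions: [(2-biphenylyl)(t-Bu)2P]Au(NCMe)SbF6 (5 mol %), H2O (20 equiv), 1,4-dioxane, 23 °C
Reagents that add atoms: water, O
Why: The cationic monovalent-gold complex binds the terminal alkyne and the C4=C5 ring alkene attacks its inner carbon from the α face, the only face the C3–O–CH2 tether can reach, to give an exo cyclopropyl gold carbene that water opens at C5 from the opposite face before protodeauration releases the exocyclic methylene. The closest known reaction type is the gold- or platinum-catalysed hydroxy- or alkoxycyclization of oxygen-tethered 1,6-enynes (nucleophile-intercepted cycloisomerization). The tetrahydrofuran ring, the only ring formed, closes in the 5-exo-dig mode through the new bond between the inner alkyne carbon (the future lactone α-carbon) and C4. C4 is controlled by the C3 stereocenter through the short tether, which allows only the cis ring fusion, and C5 by the stereospecific anti addition of carbon and oxygen across the alkene, which places the hydroxyl β, trans to the new C–C bond. The step needs exo rather than endo attack on the alkyne and capture by water rather than skeletal rearrangement or alkyne hydration; the terminal alkyne, the inductive pull of the C3 ether oxygen that localises positive charge on the distal carbon C5, the excess of water and the acylated C2 oxygen (no free hydroxyl left to add to the alkyne) are there to secure this.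

Step 10
Reactants: 14 (3aR,4S,5S,6S,7S,7aR)-6-ethenyl-4-hydroxy-6-methyl-3-methylidene-5-(prop-1-en-2-yl)octahydro-1-benzofuran-7-yl (2Z)-2-methylbut-2-enoate
Product: 15 (3aR,4S,5S,6S,7S,7aR)-4-acetoxy-6-ethenyl-6-methyl-3-methylidene-5-(prop-1-en-2-yl)octahydro-1-benzofuran-7-yl (2Z)-2-methylbut-2-enoate
Conditions: Ac2O, pyridine, DMAP (catalytic), CH2Cl2, 23 °C
Reagents that add atoms: acetic anhydride, CC(=O)OC(C)=O
Why: DMAP-catalysed O-acetylation of the secondary C5 alcohol, the only free hydroxyl, proceeds with retention.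

Step 11
Reactants: 15 (3aR,4S,5S,6S,7S,7aR)-4-acetoxy-6-ethenyl-6-methyl-3-methylidene-5-(prop-1-en-2-yl)octahydro-1-benzofuran-7-yl (2Z)-2-methylbut-2-enoate
Product: 16 (3aR,4S,5S,6S,7S,7aR)-4-acetoxy-6-ethenyl-6-methyl-3-methylidene-2-oxo-5-(prop-1-en-2-yl)octahydro-1-benzofuran-7-yl (2Z)-2-methylbut-2-enoate
Conditions: CrO3 (15 equiv), 3,5-dimethylpyrazole (15 equiv), CH2Cl2, −20 °C
Reagents that add atoms: chromium trioxide, O=[Cr](=O)=O
Why: In this allylic C–H oxidation by the hexavalent-chromium pyrazole complex the ring CH2 of the tetrahydrofuran is both allylic and α to oxygen and should be oxidized far faster than the other allylic positions, giving the α-methylene-γ-lactone without touching a stereocenter.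

Step 12
Reactants: 16 (3aR,4S,5S,6S,7S,7aR)-4-acetoxy-6-ethenyl-6-methyl-3-methylidene-2-oxo-5-(prop-1-en-2-yl)octahydro-1-benzofuran-7-yl (2Z)-2-methylbut-2-enoate
Product: 18 (3aR,4S,5R,6S,7S,7aR)-4-acetoxy-6-ethenyl-6-methyl-3-methylidene-2-oxo-5-(3-oxoprop-1-en-2-yl)octahydro-1-benzofuran-7-yl (2Z)-2-methylbut-2-enoate, via allylic alcohol 17 (not isolated)
Conditions: SeO2 (0.3 equiv), t-BuOOH (3 equiv), CH2Cl2, 23 °C; then MnO2 (20 equiv) added to the same flask, 23 °C
Reagents that add atoms: selenium dioxide, O=[Se]=O; tert-butyl hydroperoxide, CC(C)(C)OO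
Why: Selenium dioxide allylic oxidation (ene reaction followed by a 2,3-sigmatropic shift) should attack the electron-rich 1,1-disubstituted isopropenyl group at its methyl group in preference to the electron-poor lactone and ester alkenes, and MnO2 then oxidizes only the resulting primary allylic alcohol to the enal, which is the target.

## Compound list

1 | ethyl (2E)-3-methyl-4-oxobut-2-enoate | CCOC(=O)/C=C(\C)C=O | starting material
2 | (1E)-buta-1,3-dien-1-yl acetate | CC(=O)O/C=C/C=C | starting material
3 | ethyl 2α-acetoxy-1α-formyl-1β-methylcyclohex-3-ene-6β-carboxylate | O=C[C@]1(C)[C@H](OC(C)=O)C=CC[C@H]1C(=O)OCC | intermediate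
4 | ethyl 2α-acetoxy-1β-methyl-1α-vinylcyclohex-3-ene-6β-carboxylate | C=C[C@]1(C)[C@H](OC(C)=O)C=CC[C@H]1C(=O)OCC | intermediate
5 | 1β-methyl-6β-[(trimethylsilyl)acetyl]-1α-vinylcyclohex-3-en-2α-ol (silyl ketone, not isolated) | C=C[C@]1(C)[C@H](O)C=CC[C@H]1C(=O)C[Si](C)(C)C | intermediate
6 | 6β-acetyl-1β-methyl-1α-vinylcyclohex-3-en-2α-ol | C=C[C@]1(C)[C@H](O)C=CC[C@H]1C(C)=O | intermediate
7 | 6β-isopropenyl-1β-methyl-1α-vinylcyclohex-3-en-2α-ol | C=C[C@]1(C)[C@H](O)C=CC[C@H]1C(C)=C | intermediate
8 | 3α,4α-epoxy-6β-isopropenyl-1β-methyl-1α-vinylcyclohexan-2α-ol | C=C[C@]1(C)[C@H](O)[C@@H]2O[C@@H]2C[C@H]1C(C)=C | intermediate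
9 | 6β-isopropenyl-1β-methyl-1α-vinylcyclohex-4-ene-2α,3α-diol | C=C[C@]1(C)[C@H](O)[C@H](O)C=C[C@H]1C(C)=C | intermediate
10 | 3-bromoprop-1-yne (propargyl bromide) | C#CCBr | starting material
11 | 6β-isopropenyl-1β-methyl-3α-(prop-2-ynyloxy)-1α-vinylcyclohex-4-en-2α-ol | C=C[C@]1(C)[C@H](O)[C@H](OCC#C)C=C[C@H]1C(C)=C | intermediate
12 | (2Z)-2-methylbut-2-enoic anhydride (angelic anhydride) | C/C=C(/C)C(=O)OC(=O)/C(C)=C\C | starting material
13 | 6β-isopropenyl-1β-methyl-3α-(prop-2-ynyloxy)-1α-vinylcyclohex-4-en-2α-yl (2Z)-2-methylbut-2-enoate | C=C[C@]1(C)[C@H](OC(=O)/C(C)=C\C)[C@H](OCC#C)C=C[C@H]1C(C)=C | intermediate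
14 | (3aR,4S,5S,6S,7S,7aR)-6-ethenyl-4-hydroxy-6-methyl-3-methylidene-5-(prop-1-en-2-yl)octahydro-1-benzofuran-7-yl (2Z)-2-methylbut-2-enoate | C=C[C@]1(C)[C@H](OC(=O)/C(C)=C\C)[C@@H]2OCC(=C)[C@@H]2[C@@H](O)[C@H]1C(C)=C | intermediate
15 | (3aR,4S,5S,6S,7S,7aR)-4-acetoxy-6-ethenyl-6-methyl-3-methylidene-5-(prop-1-en-2-yl)octahydro-1-benzofuran-7-yl (2Z)-2-methylbut-2-enoate | C=C[C@]1(C)[C@H](OC(=O)/C(C)=C\C)[C@@H]2OCC(=C)[C@@H]2[C@@H](OC(C)=O)[C@H]1C(C)=C | intermediate
16 | (3aR,4S,5S,6S,7S,7aR)-4-acetoxy-6-ethenyl-6-methyl-3-methylidene-2-oxo-5-(prop-1-en-2-yl)octahydro-1-benzofuran-7-yl (2Z)-2-methylbut-2-enoate | C=C[C@]1(C)[C@H](OC(=O)/C(C)=C\C)[C@@H]2OC(=O)C(=C)[C@@H]2[C@@H](OC(C)=O)[C@H]1C(C)=C | intermediate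
17 | (3aR,4S,5S,6S,7S,7aR)-4-acetoxy-6-ethenyl-5-(3-hydroxyprop-1-en-2-yl)-6-methyl-3-methylidene-2-oxooctahydro-1-benzofuran-7-yl (2Z)-2-methylbut-2-enoate (allylic alcohol, not isolated) | C=C[C@]1(C)[C@H](OC(=O)/C(C)=C\C)[C@@H]2OC(=O)C(=C)[C@@H]2[C@@H](OC(C)=O)[C@H]1C(=C)CO | intermediate
18 | (3aR,4S,5R,6S,7S,7aR)-4-acetoxy-6-ethenyl-6-methyl-3-methylidene-2-oxo-5-(3-oxoprop-1-en-2-yl)octahydro-1-benzofuran-7-yl (2Z)-2-methylbut-2-enoate | C=C[C@]1(C)[C@H](OC(=O)/C(C)=C\C)[C@@H]2OC(=O)C(=C)[C@@H]2[C@@H](OC(C)=O)[C@H]1C(=C)C=O | target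

## Step count and risks

Total step count: 12. Longest linear sequence: 12 steps (from 1 and 2 to 18).

Steps most likely to fail:

Step 9. What may go wrong: closure in the endo mode to a cyclopropane-fused dihydropyran, skeletal rearrangement of the unstabilised cyclopropyl carbene before water is captured at the secondary carbon C5, or plain hydration of the alkyne. The fallback replaces π-acid catalysis by a radical cyclization with oxygen-radical capture and carries the tether one oxidation level higher; it sets out from diol 9 and comes back to the route at lactone 16. Diol 9 would be treated with N-iodosuccinimide and methoxyallene (CH2Cl2, −40 °C) to give, at the less hindered C3 hydroxyl, the mixed 2-iodoallyl methyl acetal F1. Bu3SnH with TEMPO in benzene at 70 °C should then bring about vinyl-radical 5-exo-trig cyclization onto C4 from the α face and capture of the C5 radical on the convex β face, giving the bicyclic lactol methyl ether with a piperidinyloxy group on C5 F2. Acylation of its C2 lithium alkoxide with 12 should give the angelate F3. Zn in acetic acid should cleave the N–O bond, and acetic anhydride with pyridine should then give the C5 acetate F4. Jones oxidation (CrO3, H2SO4, acetone, 0 °C) should convert the allylic methyl acetal into lactone 16.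

Step 1. What may go wrong: insufficient facial discrimination by the catalyst, or erosion of the ortho and endo preferences because the ester carbonyl competes with the aldehyde for the Lewis acid. The fallback uses auxiliary control in place of catalyst control; it sets out from 1 and comes back at 6. The dienophile 1 would be combined (BF3·OEt2, toluene, −78 °C) with the dienyl ester of (S)-O-methylmandelic acid, (1E)-buta-1,3-dien-1-yl (2S)-2-methoxy-2-phenylacetate F5, itself made from crotonaldehyde, KOt-Bu and (2S)-2-methoxy-2-phenylacetyl chloride. The diastereomeric cycloadducts are separable, and the one needed is the mandelate adduct F6 (the (S)-auxiliary is assumed to favour it; otherwise its mirror image is used). Wittig methylenation as in step 2 should give the vinyl mandelate F7, and the conditions of step 3 should cleave the auxiliary ester as they cleave the acetate and deliver 6.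

Step 7. What may go wrong: poor site selectivity between the two hydroxyls, with alkylation at C2 or at both oxygens. The fallback enforces the site by temporary protection; it sets out from epoxy alcohol 8 and comes back at 11. Alcohol 8 would be converted (NaH, 4-methoxybenzyl chloride, DMF) into its 4-methoxybenzyl ether F8; isomerization with LiNEt2 as in step 6 should give the allylic alcohol F9 with only the C3 hydroxyl free; propargylation with NaH and 10 should give the propargyl ether F10; and DDQ in wet CH2Cl2 should remove the 4-methoxybenzyl group to give 11.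

## Further compounds

F1 | step 9 | 3α-[(2-iodo-1-methoxyprop-2-en-1-yl)oxy]-6β-isopropenyl-1β-methyl-1α-vinylcyclohex-4-en-2α-ol (either acetal epimer) | C=C[C@]1(C)[C@H](O)[C@H](OC(OC)C(I)=C)C=C[C@H]1C(C)=C
F2 | step 9 | 6-ethenyl-2-methoxy-6-methyl-3-methylidene-5-(prop-1-en-2-yl)-4-[(2,2,6,6-tetramethylpiperidin-1-yl)oxy]octahydro-1-benzofuran-7-ol (ring stereocentres as in 14; either epimer at the acetal carbon) | C=C[C@]1(C)[C@H](O)[C@@H]2OC(OC)C(=C)[C@@H]2[C@@H](ON3C(C)(C)CCCC3(C)C)[C@H]1C(C)=C
F3 | step 9 | 6-ethenyl-2-methoxy-6-methyl-3-methylidene-5-(prop-1-en-2-yl)-4-[(2,2,6,6-tetramethylpiperidin-1-yl)oxy]octahydro-1-benzofuran-7-yl (2Z)-2-methylbut-2-enoate | C=C[C@]1(C)[C@H](OC(=O)/C(C)=C\C)[C@@H]2OC(OC)C(=C)[C@@H]2[C@@H](ON3C(C)(C)CCCC3(C)C)[C@H]1C(C)=C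
F4 | step 9 | 4-acetoxy-6-ethenyl-2-methoxy-6-methyl-3-methylidene-5-(prop-1-en-2-yl)octahydro-1-benzofuran-7-yl (2Z)-2-methylbut-2-enoate | C=C[C@]1(C)[C@H](OC(=O)/C(C)=C\C)[C@@H]2OC(OC)C(=C)[C@@H]2[C@@H](OC(C)=O)[C@H]1C(C)=C
F5 | step 1 | (1E)-buta-1,3-dien-1-yl (2S)-2-methoxy-2-phenylacetate | CO[C@H](C(=O)O/C=C/C=C)c1ccccc1
F6 | step 1 | ethyl 1α-formyl-2α-{[(2S)-2-methoxy-2-phenylacetyl]oxy}-1β-methylcyclohex-3-ene-6β-carboxylate | O=C[C@]1(C)[C@H](OC(=O)[C@@H](OC)c2ccccc2)C=CC[C@H]1C(=O)OCC
F7 | step 1 | ethyl 2α-{[(2S)-2-methoxy-2-phenylacetyl]oxy}-1β-methyl-1α-vinylcyclohex-3-ene-6β-carboxylate | C=C[C@]1(C)[C@H](OC(=O)[C@@H](OC)c2ccccc2)C=CC[C@H]1C(=O)OCC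
F8 | step 7 | 3α,4α-epoxy-6β-isopropenyl-2α-[(4-methoxybenzyl)oxy]-1β-methyl-1α-vinylcyclohexane | C=C[C@]1(C)[C@H](OCc2ccc(OC)cc2)[C@@H]3O[C@@H]3C[C@H]1C(C)=C
F9 | step 7 | 6β-isopropenyl-2α-[(4-methoxybenzyl)oxy]-1β-methyl-1α-vinylcyclohex-4-en-3α-ol | C=C[C@]1(C)[C@H](OCc2ccc(OC)cc2)[C@H](O)C=C[C@H]1C(C)=C
F10 | step 7 | 6β-isopropenyl-2α-[(4-methoxybenzyl)oxy]-1β-methyl-3α-(prop-2-ynyloxy)-1α-vinylcyclohex-4-ene | C=C[C@]1(C)[C@H](OCc2ccc(OC)cc2)[C@H](OCC#C)C=C[C@H]1C(C)=C
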